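Halimane numbering is used (ring A: C1–C5, C10; ring B: C5–C10; C4 carries C18 acetoxymethyl; side chain C11–C15). The route rests on cutting the C7–C10 bond of a cyclobutanone (C7–C8–C9–C10) that already holds the three contiguous centres, and inserting a tethered alkyne (C5≡C6) into it. This rhodium-catalysed cut-and-sew step enlarges the four-membered ring by two carbons to the ring-B cyclohexenone, closes ring A and places the C5=C6–C7=O enone in one operation; it exploits that the enone β-carbon C5 is the ring-fusion atom next to C10–H. The precursor is a 2,3,3,4-substituted cyclobutanone from a keteniminium [2+2] cycloaddition on an (E)-trisubstituted alkene.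

Key step: step 15

Remark (numbering): C17 is the methyl on C8, C19 the methyl on C4, C20 the methyl on C9, C16 the methyl on C13; the target is (4R,8R,9S,10S,13R).
Remark (assumption): the facial sense of the auxiliary in step 14 is assigned from a steric model only (alkene approaches C7 anti to the C8 methyl, with C10–H rather than C1 turned toward the nearer pyrrolidine methyl). On this model the (2R,5R)-amide gives 26; if the first run shows the opposite sense, the (2S,5S)-amide is used with nothing else changed.
Remark (C8): C8 is left open on purpose in 25–27 and is set in step 16.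

Step 1
Reactants: 1 pent-1-en-4-yne
Product: 4 (2E)-3-methylhexa-2,5-dien-1-ol, via alkenylalane 2 (not isolated), via lithium alkenylaluminate 3 (not isolated)
Conditions: Me3Al (2 equiv), Cp2ZrCl2 (25 mol %), ClCH2CH2Cl, rt; volatiles off; n-BuLi, THF–hexane, −78 → 0 °C; (CH2O)n, rt; H2O work-up
Reagents that add atoms: trimethylaluminium (C[Al](C)C); formaldehyde from paraformaldehyde (C=O)
Why: Zr-catalysed Negishi carboalumination adds Me–Al syn and with aluminium on the terminal carbon across the alkyne only, which fixes the (E)-trisubstituted alkene, and the derived aluminate is hydroxymethylated by formaldehyde with retention.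

Step 2
Reactants: 4 (2E)-3-methylhexa-2,5-dien-1-ol
Product: 5 (2S,3S)-epoxy alcohol
Conditions: Ti(OiPr)4 (10 mol %), L-(+)-diethyl tartrate (12 mol %), t-BuOOH, 4 Å MS, CH2Cl2, −20 °C
Reagents that add atoms: tert-butyl hydroperoxide (CC(C)(C)OO)
Why: Sharpless asymmetric epoxidation touches only the allylic alkene, and L-(+)-tartrate should give the (2S,3S)-epoxide as it does for geraniol, which is the source of the C4 configuration.

Step 3
Reactants: 5 (2S,3S)-epoxy alcohol
Product: 6 epoxy TBS ether
Conditions: TBSCl, imidazole, DMF, rt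
Reagents that add atoms: tert-butyldimethylsilyl chloride (CC(C)(C)[Si](C)(C)Cl)
Why: Standard silylation of the primary alcohol installs the siloxymethyl group that has to migrate in step 4.

Step 4
Reactants: 6 epoxy TBS ether
Product: 7 (2S)-2-(TBS-oxymethyl)-2-methylpent-4-enal
Conditions: methylaluminium bis(4-bromo-2,6-di-tert-butylphenoxide) (MABR, 20 mol %), CH2Cl2, −78 → −40 °C
Reagents that add atoms: none
Why: MABR-promoted epoxy silyl ether to β-siloxy aldehyde rearrangement (semipinacol type) ionises the tertiary C–O bond and shifts the siloxymethyl group anti to it, so the epoxide chirality is transferred with inversion to the new quaternary carbon (future C4).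

Step 5
Reactants: 7 (2S)-2-(TBS-oxymethyl)-2-methylpent-4-enal
Product: 8 (2R)-terminal alkyne TBS ether
Conditions: dimethyl (1-diazo-2-oxopropyl)phosphonate, K2CO3, MeOH, 0 °C → rt
Reagents that add atoms: dimethyl (1-diazo-2-oxopropyl)phosphonate (COP(=O)(OC)C(=[N+]=[N-])C(C)=O)
Why: Seyferth–Gilbert homologation with the Ohira–Bestmann reagent turns the non-enolisable aldehyde carbon into C5 and adds C6 without touching the quaternary centre.

Step 6
Reactants: 8 (2R)-terminal alkyne TBS ether
Product: 10 (2R)-silyl alkyne TBS ether, via lithium acetylide 9 (not isolated)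
Conditions: n-BuLi, THF, −78 °C; Me3SiCl, −78 °C → rt
Reagents that add atoms: chlorotrimethylsilane (C[Si](C)(C)Cl)
Why: Acetylide silylation caps the alkyne so that it stays inert in the hydroboration of step 12 and toward the keteniminium of step 14 and enters step 15 as an internal alkyne.

Step 7
Reactants: 10 (2R)-silyl alkyne TBS ether
Product: 11 (2R)-2-methyl-2-[(trimethylsilyl)ethynyl]pent-4-en-1-yl acetate
Conditions: Ac2O (3 equiv), Cu(OTf)2 (5 mol %), CH2Cl2, rt
Reagents that add atoms: acetic anhydride (CC(=O)OC(C)=O)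
Why: Lewis-acid-catalysed acylative cleavage converts the primary TBS ether directly into the acetate of the target without fluoride, which would also cleave the alkynyl silane.

Step 8
Reactants: 12 (R)-citronellic acid
Product: 13 tert-butyl (R)-citronellate
Conditions: tert-butyl 2,2,2-trichloroacetimidate (2 equiv), BF3·OEt2 (2 mol %), cyclohexane–CH2Cl2, rt
Reagents that add atoms: tert-butyl 2,2,2-trichloroacetimidate (CC(C)(C)OC(=N)C(Cl)(Cl)Cl)
Why: Imidate tert-butylation gives an ester that survives the basic and organometallic steps and is later removed by acid without loss of the acetate; C13 comes from the chiral pool.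

Step 9
Reactants: 13 tert-butyl (R)-citronellate
Product: 15 tert-butyl (3R)-3-methyl-6-oxohexanoate, via secondary ozonide 14 (not isolated)
Conditions: O3, CH2Cl2, −78 °C; PPh3, −78 °C → rt
Reagents that add atoms: ozone ([O-][O+]=O)
Why: Ozonolysis of the trisubstituted alkene with reductive work-up (Criegee mechanism) cuts off acetone and leaves the aldehyde carbon that becomes C9.

Step 10
Reactants: 15 tert-butyl (3R)-3-methyl-6-oxohexanoate
Product: 16 tert-butyl (3R)-3-methylhept-6-ynoate
Conditions: dimethyl (1-diazo-2-oxopropyl)phosphonate, K2CO3, MeOH, 0 °C → rt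
Reagents that add atoms: dimethyl (1-diazo-2-oxopropyl)phosphonate (COP(=O)(OC)C(=[N+]=[N-])C(C)=O)
Why: Seyferth–Gilbert homologation under carbonate conditions is tolerated by the enolisable aldehyde and the tert-butyl ester, and C13 (β to the ester) cannot epimerise.

Step 11
Reactants: 16 tert-butyl (3R)-3-methylhept-6-ynoate
Product: 18 tert-butyl (3R,6E)-7-iodo-3,6-dimethylhept-6-enoate, via alkenylalane 17 (not isolated)
Conditions: Me3Al (2.5 equiv), Cp2ZrCl2 (20 mol %), H2O (1 equiv), CH2Cl2, −20 °C; I2, THF, −20 → 0 °C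
Reagents that add atoms: trimethylaluminium (C[Al](C)C); iodine (II)
Why: Water-accelerated Negishi carboalumination at low temperature (to spare the ester) followed by iodinolysis with retention gives the (E)-2-methyl-1-iodoalkene, with C20 on C9 and iodine on C10.

Step 12
Reactants: 11 (2R)-2-methyl-2-[(trimethylsilyl)ethynyl]pent-4-en-1-yl acetate; 18 tert-butyl (3R,6E)-7-iodo-3,6-dimethylhept-6-enoate
Product: 20 (E)-enyne diester, via B-alkyl-9-BBN 19 (not isolated)
Conditions: 9-BBN, THF, 0 °C → rt; then 18, PdCl2(dppf) (5 mol %), AsPh3 (10 mol %), K3PO4, DMF–H2O, rt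
Reagents that add atoms: none
Why: 9-BBN hydroborates only the terminal alkene (boron on C1) and the B-alkyl Suzuki–Miyaura coupling joins C1 to C10 with retention of the (E)-geometry.

Step 13
Reactants: 21 (2R,5R)-2,5-dimethylpyrrolidine; 22 propanoyl chloride
Product: 23 1-[(2R,5R)-2,5-dimethylpyrrolidin-1-yl]propan-1-one
Conditions: Et3N, CH2Cl2, 0 °C → rt
Reagents that add atoms: none
Why: Schotten–Baumann-type N-acylation gives the C2-symmetric chiral amide that supplies C7, C8 and C17.

Step 14
Reactants: 20 (E)-enyne diester; 23 1-[(2R,5R)-2,5-dimethylpyrrolidin-1-yl]propan-1-one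
Product: 26 cyclobutanone (C8 epimers), via keteniminium triflate 24 (not isolated), via cyclobutaniminium triflate 25 (not isolated)
Conditions: 23 (1.3 equiv), Tf2O, 2,4,6-collidine, ClCH2CH2Cl, −20 °C → rt; then 20, 80 °C; then aq NaHCO3, rt
Reagents that add atoms: water (O)
Why: In this keteniminium–alkene [2+2] cycloaddition the central carbon (C7) bonds to the less substituted alkene carbon C10 and closure at the tertiary cation C9 is suprafacial, so the (E)-geometry fixes C9/C10 (H10 cis to C11), the C2-symmetric auxiliary is to choose the alkene face (see assumption), C8 is not controlled, and the hindered silyl alkyne should not compete.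

Step 15
Reactants: 26 cyclobutanone (C8 epimers)
Product: 27 6-silyl bicyclic enone tert-butyl ester (C8 epimers)
Conditions: [Rh(C2H4)2Cl]2 (5 mol %), PMe2Ph (20 mol %), 1,4-dioxane (0.02 M), 130 °C, sealed tube
Reagents that add atoms: none
Why: Rh(I), held by the tethered alkyne, inserts into the proximal C7–C10 bond to give a rhodacyclopentanone, the alkyne then inserts syn into Rh–C10 and C6–C7 reductive elimination releases the cyclohexenone. The closest known reaction type is the intramolecular rhodium-catalysed cut-and-sew coupling of cyclobutanones with alkynes tethered at the α-carbon, which gives fused cyclohexenones. Ring A closes in the 6-exo-dig mode (C10 onto C5), while ring B is not closed anew but grows from four to six members by taking C5 and C6 into the C7–C10 bond. No new stereocentre is formed: C10 is retained because oxidative addition and migratory insertion both proceed with retention at carbon, and C4, C9 and C13 are spectators. The step needs C7–C10 rather than C7–C8 cleavage, which the alkyne on C10 should secure because only that rhodacycle can be trapped, and insertion rather than decarbonylation, which the small electron-rich phosphine should favour.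

Step 16
Reactants: 27 6-silyl bicyclic enone tert-butyl ester (C8 epimers)
Product: 29 (8R)-6-silyl bicyclic enone tert-butyl ester, via trilithium trienolate 28 (not isolated)
Conditions: LDA (3.5 equiv), THF, −78 °C (27 added to the base); AcOH, −78 °C
Reagents that add atoms: none
Why: Kinetic α′-deprotonation by LDA gives the cross-conjugated dienolate without touching C10–H, and protonation anti to the pseudo-axial C20 methyl places H8 on the α face and C17 equatorial (8R), which is also the more stable epimer, while the two ester enolates are simply reprotonated.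

Step 17
Reactants: 29 (8R)-6-silyl bicyclic enone tert-butyl ester
Product: 31 CNP0210381.1, via silyl acid 30 (not isolated)
Conditions: TFA–CH2Cl2 (1:1), rt; then neat TFA, 40 °C
Reagents that add atoms: none
Why: Acidolysis of the tert-butyl ester (isobutene loss) and protodesilylation of the α-silyl enone by ipso protonation at C6 (tertiary β-silyl cation at C5) should leave the acetate, the enone and all stereocentres untouched.

Compound list
1 | pent-1-en-4-yne | C=CCC#C | starting material
2 | dimethyl[(1E)-2-methylpenta-1,4-dien-1-yl]alane | C=CC/C(C)=C/[Al](C)C | intermediate (not isolated)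
3 | lithium butyl(dimethyl)[(1E)-2-methylpenta-1,4-dien-1-yl]aluminate | [Li+].CCCC[Al-](C)(C)/C=C(\C)CC=C | intermediate (not isolated)
4 | (2E)-3-methylhexa-2,5-dien-1-ol | OC/C=C(\C)CC=C | intermediate
5 | [(2S,3S)-3-methyl-3-(prop-2-en-1-yl)oxiran-2-yl]methanol | OC[C@@H]1O[C@@]1(C)CC=C | intermediate
6 | tert-butyl(dimethyl){[(2S,3S)-3-methyl-3-(prop-2-en-1-yl)oxiran-2-yl]methoxy}silane | CC(C)(C)[Si](C)(C)OC[C@@H]1O[C@@]1(C)CC=C | intermediate
7 | (2S)-2-({[tert-butyl(dimethyl)silyl]oxy}methyl)-2-methylpent-4-enal | O=C[C@](C)(CO[Si](C)(C)C(C)(C)C)CC=C | intermediate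
8 | tert-butyl{[(2R)-2-ethynyl-2-methylpent-4-en-1-yl]oxy}dimethylsilane | C#C[C@](C)(CO[Si](C)(C)C(C)(C)C)CC=C | intermediate
9 | lithium acetylide of 8 | [Li]C#C[C@](C)(CO[Si](C)(C)C(C)(C)C)CC=C | intermediate (not isolated)
10 | tert-butyl(dimethyl)({(2R)-2-methyl-2-[(trimethylsilyl)ethynyl]pent-4-en-1-yl}oxy)silane | C[Si](C)(C)C#C[C@](C)(CO[Si](C)(C)C(C)(C)C)CC=C | intermediate
11 | (2R)-2-methyl-2-[(trimethylsilyl)ethynyl]pent-4-en-1-yl acetate | CC(=O)OC[C@](C)(CC=C)C#C[Si](C)(C)C | intermediate
12 | (3R)-3,7-dimethyloct-6-enoic acid, (R)-citronellic acid | CC(C)=CCC[C@@H](C)CC(=O)O | starting material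
13 | tert-butyl (3R)-3,7-dimethyloct-6-enoate | CC(C)=CCC[C@@H](C)CC(=O)OC(C)(C)C | intermediate
14 | tert-butyl (3R)-5-(5,5-dimethyl-1,2,4-trioxolan-3-yl)-3-methylpentanoate, ozonide, both epimers at the trioxolane carbon | CC1(C)OOC(CC[C@@H](C)CC(=O)OC(C)(C)C)O1 | intermediate (not isolated)
15 | tert-butyl (3R)-3-methyl-6-oxohexanoate | O=CCC[C@@H](C)CC(=O)OC(C)(C)C | intermediate
16 | tert-butyl (3R)-3-methylhept-6-ynoate | C#CCC[C@@H](C)CC(=O)OC(C)(C)C | intermediate
17 | tert-butyl (3R,6E)-7-(dimethylalumanyl)-3,6-dimethylhept-6-enoate | C[Al](C)/C=C(\C)CC[C@@H](C)CC(=O)OC(C)(C)C | intermediate (not isolated)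
18 | tert-butyl (3R,6E)-7-iodo-3,6-dimethylhept-6-enoate | I/C=C(\C)CC[C@@H](C)CC(=O)OC(C)(C)C | intermediate
19 | (2R)-5-(9-borabicyclo[3.3.1]nonan-9-yl)-2-methyl-2-[(trimethylsilyl)ethynyl]pentyl acetate | CC(=O)OC[C@](C)(CCCB1C2CCCC1CCC2)C#C[Si](C)(C)C | intermediate (not isolated)
20 | tert-butyl (3R,6E,11R)-11-(acetoxymethyl)-3,6,11-trimethyl-13-(trimethylsilyl)tridec-6-en-12-ynoate | CC(=O)OC[C@](C)(CCC/C=C(\C)CC[C@@H](C)CC(=O)OC(C)(C)C)C#C[Si](C)(C)C | intermediate
21 | (2R,5R)-2,5-dimethylpyrrolidine | C[C@@H]1CC[C@@H](C)N1 | starting material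
22 | propanoyl chloride | CCC(Cl)=O | starting material
23 | 1-[(2R,5R)-2,5-dimethylpyrrolidin-1-yl]propan-1-one | CCC(=O)N1[C@H](C)CC[C@H]1C | intermediate
24 | (2R,5R)-2,5-dimethyl-1-(prop-1-en-1-ylidene)pyrrolidinium triflate, keteniminium salt | CC=C=[N+]1[C@H](C)CC[C@H]1C.[O-]S(=O)(=O)C(F)(F)F | intermediate (not isolated)
25 | cyclobutaniminium triflate: iminium of 26 with the auxiliary (C9 R, C10 S, C8 epimers, centre left open) | CC(=O)OC[C@](C)(CCC[C@@H]1C(=[N+]2[C@H](C)CC[C@H]2C)C(C)[C@@]1(C)CC[C@@H](C)CC(=O)OC(C)(C)C)C#C[Si](C)(C)C.[O-]S(=O)(=O)C(F)(F)F | intermediate (not isolated)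
26 | tert-butyl (3R)-5-[(1R,2S)-2-[(4R)-4-(acetoxymethyl)-4-methyl-6-(trimethylsilyl)hex-5-yn-1-yl]-1,4-dimethyl-3-oxocyclobutyl]-3-methylpentanoate; ring C1 = C9, C2 = C10, C3 = C7, C4 = C8 (both epimers, centre left open) | CC(=O)OC[C@](C)(CCC[C@@H]1C(=O)C(C)[C@@]1(C)CC[C@@H](C)CC(=O)OC(C)(C)C)C#C[Si](C)(C)C | intermediate
27 | tert-butyl (4R,9S,10S,13R)-18-acetoxy-7-oxo-6-(trimethylsilyl)halim-5-en-15-oate (numbering of the skeleton only; C8 epimers, centre left open) | CC(=O)OC[C@]1(C)CCC[C@@H]2C1=C([Si](C)(C)C)C(=O)C(C)[C@@]2(C)CC[C@@H](C)CC(=O)OC(C)(C)C | intermediate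
28 | trilithium trienolate of 27 (C7/C8 dienolate, acetate enolate, tert-butyl ester enolate) | [Li+].[Li+].[Li+].[O-]C(=C)OC[C@]1(C)CCC[C@@H]2C1=C([Si](C)(C)C)C([O-])=C(C)[C@@]2(C)CC[C@@H](C)C=C([O-])OC(C)(C)C | intermediate (not isolated)
29 | tert-butyl (4R,8R,9S,10S,13R)-18-acetoxy-7-oxo-6-(trimethylsilyl)halim-5-en-15-oate | CC(=O)OC[C@]1(C)CCC[C@@H]2C1=C([Si](C)(C)C)C(=O)[C@H](C)[C@@]2(C)CC[C@@H](C)CC(=O)OC(C)(C)C | intermediate
30 | (4R,8R,9S,10S,13R)-18-acetoxy-7-oxo-6-(trimethylsilyl)halim-5-en-15-oic acid | CC(=O)OC[C@]1(C)CCC[C@@H]2C1=C([Si](C)(C)C)C(=O)[C@H](C)[C@@]2(C)CC[C@@H](C)CC(=O)O | intermediate (not isolated)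
31 | CNP0210381.1, (3R)-5-[(1S,2R,5R,8aS)-5-(acetoxymethyl)-1,2,5-trimethyl-3-oxo-1,2,3,5,6,7,8,8a-octahydronaphthalen-1-yl]-3-methylpentanoic acid | CC(=O)OC[C@]1(C)CCC[C@@H]2C1=CC(=O)[C@H](C)[C@@]2(C)CC[C@@H](C)CC(=O)O | target

Total step count: 17.
Longest linear sequence: 12 steps (steps 1–7, 12, 14–17).

Steps most likely to fail

Step 15. The acyl-rhodium intermediate may lose CO and collapse to a cyclopropane, the alkyne flanked by a quaternary carbon and a silyl group may insert too slowly, β-hydride loss toward C1 may open the ring, or the C7–C8 bond may be cut instead. The fallback changes both the alkyne and the way the C–C bond is activated. It sets out from 26, whose alkynyl silane is removed with catalytic AgNO3 in aqueous acetone to give the terminal-alkyne cyclobutanone F1. F1 is condensed in situ with 2-amino-3-picoline, so that a transient ketimine directs rhodium into the C7–C10 bond ([Rh(C2H4)2Cl]2, electron-poor triarylphosphine, dioxane, 150 °C), and insertion of the unhindered alkyne should give the des-silyl enone tert-butyl ester F2 as C8 epimers. Kinetic deprotonation and protonation as in step 16 should give the (8R)-enone tert-butyl ester F3, and TFA as in step 17 brings the fallback back to the route at 31.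

Step 14. The auxiliary may discriminate poorly between the faces of an acyclic trisubstituted alkene, or in the sense opposite to the assumption, which would give C9/C10 diastereomers relative to C4 and C13. The fallback sets out from 20 and uses catalyst control in a different cycloaddition: a chiral oxazaborolidinium Lewis acid promotes the [2+2] reaction of 20 with 2,2,2-trifluoroethyl buta-2,3-dienoate to the alkylidenecyclobutane F4 (exocyclic enoate, E/Z immaterial). Ozonolysis (O3, then Me2S) cleaves the enoate to the cyclobutanone lacking C17 F5. Selective enolisation of the ketone at its CH2 group (LiHMDS, 1.05 equiv, THF, −78 °C) and MeI then give 26, where the fallback rejoins the route.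

Step 16. Protonation may be poorly face-selective, some γ-deprotonation may erode C10, and the ester enolates may undergo Claisen or Michael side reactions. The fallback sets out from 27 and avoids strong base: soft enolisation (Me3SiOTf, Et3N, CH2Cl2, −78 °C) should give the isolable 7-trimethylsilyloxy-5,7-diene F6. Its protonolysis in TFA under the conditions of step 17 should deliver H8 from the α face while the tert-butyl and both silyl groups are lost, so the fallback comes back to the route at 31.

Further compounds
F1 | step 15 | 26 without the trimethylsilyl group, terminal-alkyne cyclobutanone (C8 epimers, centre left open) | CC(=O)OC[C@](C)(CCC[C@@H]1C(=O)C(C)[C@@]1(C)CC[C@@H](C)CC(=O)OC(C)(C)C)C#C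
F2 | step 15 | tert-butyl (4R,9S,10S,13R)-18-acetoxy-7-oxohalim-5-en-15-oate (C8 epimers, centre left open) | CC(=O)OC[C@]1(C)CCC[C@@H]2C1=CC(=O)C(C)[C@@]2(C)CC[C@@H](C)CC(=O)OC(C)(C)C
F3 | step 15 | tert-butyl (4R,8R,9S,10S,13R)-18-acetoxy-7-oxohalim-5-en-15-oate | CC(=O)OC[C@]1(C)CCC[C@@H]2C1=CC(=O)[C@H](C)[C@@]2(C)CC[C@@H](C)CC(=O)OC(C)(C)C
F4 | step 14 | alkylidenecyclobutane: 26 with C7=CH–CO2CH2CF3 in place of C7=O and without C17 (E/Z) | CC(=O)OC[C@](C)(CCC[C@@H]1C(=CC(=O)OCC(F)(F)F)C[C@@]1(C)CC[C@@H](C)CC(=O)OC(C)(C)C)C#C[Si](C)(C)C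
F5 | step 14 | cyclobutanone 26 lacking the C8 methyl (C17) | CC(=O)OC[C@](C)(CCC[C@@H]1C(=O)C[C@@]1(C)CC[C@@H](C)CC(=O)OC(C)(C)C)C#C[Si](C)(C)C
F6 | step 16 | tert-butyl (4R,9S,10S,13R)-18-acetoxy-6-(trimethylsilyl)-7-(trimethylsilyloxy)halima-5,7-dien-15-oate | CC(=O)OC[C@]1(C)CCC[C@@H]2C1=C([Si](C)(C)C)C(O[Si](C)(C)C)=C(C)[C@@]2(C)CC[C@@H](C)CC(=O)OC(C)(C)C
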